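Lactone numbering used throughout: O1, C2(=O), C3=C4, C5 (acyloxy), C6, then C7=C8–C9O2H; the acyl chain carbons are primed.

Retrosynthesis cuts the C5–O dienoyl ester bond, then the alkenes C3=C4 (ring) and C7=C8 (chain) by metathesis, then the acrylate ester bond O1–C2.
Enabling feature: C5 and C6 form a threo (S,S) 1,2-dioxygenated pair, each bonded to one alkene carbon (C4 in the ring, C7 outside it), which is (3S,4S)-hexa-1,5-diene-3,4-diol; its two hydroxyls are equivalent by C2 symmetry.
Forward: an L-tartrate acetonide gives the divinyl diol, then its mono-silyl ether and acrylate; one ruthenium-catalysed operation closes the six-membered lactone (the only ring) at C3=C4 and then joins tert-butyl acrylate at C7=C8.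
The chain is completed by desilylation, esterification of the C5 hydroxyl with (2E,4E,6S)-4,6-dimethyldodeca-2,4-dienoic acid (from octanoyl chloride by auxiliary-controlled methylation and two olefinations), and acidolysis of the tert-butyl ester.
Stereochemistry: C5 and C6 come unchanged from L-tartaric acid, C6′ from an Evans methylation, the E alkenes from stabilised-ylide and phosphonate olefinations and from thermodynamic cross metathesis, and the Z ring alkene from ring constraint.

Key step: step 5

Assumption: the acetonide diester 1 is bought as such; it is the 2,3-O-isopropylidene derivative of dimethyl L-tartrate and is otherwise one acetalisation away from the tartrate ester.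

Step 1
Reactants: 1 dimethyl (4R,5R)-2,2-dimethyl-1,3-dioxolane-4,5-dicarboxylate
Product: 3 (4S,5S)-4,5-diethenyl-2,2-dimethyl-1,3-dioxolane, via dialdehyde 2 (not isolated)
Conditions: i-Bu2AlH (2.1 equiv), toluene, −78 °C; then Ph3P=CH2 (from Ph3PCH3Br, n-BuLi, THF), −78 °C to rt
Reagents that add atoms: methyltriphenylphosphonium bromide, C[P+](c1ccccc1)(c1ccccc1)c1ccccc1.[Br-]
Why: One-pot partial ester reduction and Wittig methylenation, in which each ester is held at −78 °C as its aluminium hemiacetal and releases the aldehyde only as the ylide consumes it, so the configurationally labile α-alkoxy dialdehyde is never accumulated and both stereocentres are carried over unchanged.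

Step 2
Reactants: 3 (4S,5S)-4,5-diethenyl-2,2-dimethyl-1,3-dioxolane
Product: 4 (3S,4S)-hexa-1,5-diene-3,4-diol
Conditions: sulfonic acid ion-exchange resin (H+ form), MeOH/H2O 9:1, 40 °C
Reagents that add atoms: none
Why: Acid-catalysed acetal hydrolysis frees the C2-symmetric diol by cleavage at the acetal carbon only, so no C–O bond at either stereocentre is broken.

Step 3
Reactants: 4 (3S,4S)-hexa-1,5-diene-3,4-diol
Product: 5 (3S,4S)-4-[(tert-butyldimethylsilyl)oxy]hexa-1,5-dien-3-ol
Conditions: NaH (1.0 equiv), THF, 0 °C; then TBSCl (1.0 equiv), 0 °C to rt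
Reagents that add atoms: tert-butyldimethylsilyl chloride, CC(C)(C)[Si](C)(C)Cl
Why: O-silylation of the monosodium alkoxide of a symmetric diol, in which the two hydroxyls are homotopic so that only the degree of silylation has to be controlled by the single equivalent of base and silyl chloride, with diol and bis-ether recyclable.

Step 4
Reactants: 5 (3S,4S)-4-[(tert-butyldimethylsilyl)oxy]hexa-1,5-dien-3-ol; 6 acryloyl chloride
Product: 7 (3S,4S)-4-[(tert-butyldimethylsilyl)oxy]hexa-1,5-dien-3-yl prop-2-enoate
Conditions: Et3N, 4-(dimethylamino)pyridine (cat.), CH2Cl2, −20 to 0 °C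
Reagents that add atoms: none
Why: O-acylation of the secondary alcohol with an acid chloride (nucleophilic acyl substitution under amine base), in which any 1,2-silyl shift is degenerate because of the C2 symmetry of the diol core.

Step 5
Reactants: 7 (3S,4S)-4-[(tert-butyldimethylsilyl)oxy]hexa-1,5-dien-3-yl prop-2-enoate; 8 tert-butyl prop-2-enoate (tert-butyl acrylate)
Product: 10 tert-butyl (E)-3-[(2S,3S)-3-[(tert-butyldimethylsilyl)oxy]-6-oxo-3,6-dihydro-2H-pyran-2-yl]prop-2-enoate, via vinyl lactone 9 (not isolated)
Conditions: second-generation Hoveyda–Grubbs catalyst RuCl2(H2IMes)(=CH-C6H4-2-O-i-Pr) (H2IMes = 1,3-dimesitylimidazolidin-2-ylidene; 5 mol%), toluene (0.02 M), 80 °C until 7 is consumed; then 8 (10 equiv) and a second 5 mol% of the catalyst, 80 °C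
Reagents that add atoms: none
Why: Olefin metathesis by the Chauvin mechanism: the ruthenium alkylidene loads on a terminal vinyl group, and when it sits on the vinyl group of the silyloxy carbon (future C5) a [2+2] cycloaddition to the acrylate C=C and cycloreversion of the ruthenacyclobutane expel ethene and form C3=C4. The ring closes by ring-closing metathesis of a 1,7-diene to the six-membered α,β-unsaturated δ-lactone, whose endocyclic alkene can only be Z; the closest known reaction type is the ring-closing metathesis of acrylates of homoallylic alcohols to 5,6-dihydropyran-2-ones run in one flask with an acrylate cross metathesis. No stereocentre is formed and none is at risk, since no bond to C5 or C6 is broken and both carry their configuration over from the tartrate. The step needs ring-size selectivity, which the substrate secures because closure onto the vinyl group of the acyloxy carbon (future C6) would have to give a more strained butenolide, a closure that is slow for acrylates, while alkylidene exchange between the two vinyl groups is reversible and drains into the six-membered ring. It needs the ring closure to precede the cross coupling, which dilution and the late addition of tert-butyl acrylate secure, so that the C5 vinyl group is never capped as an unreactive enoate. It needs E geometry at C7=C8, which follows from the thermodynamic preference of acrylate cross metathesis at the one remaining monosubstituted alkene; the Z-disubstituted, electron-poor ring alkene and the silyl-protected C5 oxygen offer no competing site.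

Step 6
Reactants: 10 tert-butyl (E)-3-[(2S,3S)-3-[(tert-butyldimethylsilyl)oxy]-6-oxo-3,6-dihydro-2H-pyran-2-yl]prop-2-enoate
Product: 11 tert-butyl (E)-3-[(2S,3S)-3-hydroxy-6-oxo-3,6-dihydro-2H-pyran-2-yl]prop-2-enoate
Conditions: HF·pyridine, THF/pyridine, 0 °C to rt
Reagents that add atoms: none
Why: Fluoride-mediated desilylation at the Si–O bond under mildly acidic, buffered conditions leaves the tert-butyl ester intact and avoids the base-induced acyl migration or elimination to which the hydroxy lactone is prone.

Step 7
Reactants: 12 (S)-4-benzyloxazolidin-2-one; 13 octanoyl chloride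
Product: 14 (S)-4-benzyl-3-octanoyloxazolidin-2-one
Conditions: n-BuLi, THF, −78 °C; then 13, −78 to 0 °C
Reagents that add atoms: none
Why: N-acylation of the lithiated oxazolidinone by the acid chloride (nucleophilic acyl substitution) gives the imide needed for auxiliary-controlled alkylation.

Step 8
Reactants: 14 (S)-4-benzyl-3-octanoyloxazolidin-2-one
Product: 15 (S)-4-benzyl-3-[(S)-2-methyloctanoyl]oxazolidin-2-one
Conditions: NaN(SiMe3)2, THF, −78 °C; then MeI, −78 °C
Reagents that add atoms: iodomethane, CI
Why: Evans asymmetric alkylation, in which the chelated Z sodium enolate holds the hexyl chain in the enolate plane and is methylated on the face opposite the C4 benzyl group, which sets the new α-stereocentre as S; the minor diastereomer should be separable by chromatography.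

Step 9
Reactants: 15 (S)-4-benzyl-3-[(S)-2-methyloctanoyl]oxazolidin-2-one
Product: 16 (S)-2-methyloctan-1-ol
Conditions: LiBH4, MeOH (1 equiv), Et2O, 0 °C
Reagents that add atoms: none
Why: Reductive cleavage of the auxiliary by hydride attack at the exocyclic imide carbonyl gives the primary alcohol without enolisation of the α-stereocentre and returns the oxazolidinone.

Step 10
Reactants: 16 (S)-2-methyloctan-1-ol
Product: 17 (S)-2-methyloctanal
Conditions: PhI(OAc)2, 2,2,6,6-tetramethylpiperidin-1-oxyl (10 mol%), CH2Cl2, rt; used at once
Reagents that add atoms: none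
Why: Oxoammonium-mediated alcohol oxidation (nitroxyl catalysis with PhI(OAc)2 as terminal oxidant) stops at the aldehyde under nearly neutral conditions, so the α-methyl stereocentre is not epimerised.

Step 11
Reactants: 17 (S)-2-methyloctanal; 18 2-(triphenylphosphoranylidene)propanal
Product: 19 (2E,4S)-2,4-dimethyldec-2-enal
Conditions: toluene, 90 °C
Reagents that add atoms: none
Why: Wittig olefination with a stabilised formyl ylide gives the trisubstituted E enal because oxaphosphetane formation is reversible, and the conjugated product is too unreactive towards this weakly nucleophilic ylide to be homologated again.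

Step 12
Reactants: 19 (2E,4S)-2,4-dimethyldec-2-enal; 20 triethyl phosphonoacetate
Product: 21 ethyl (2E,4E,6S)-4,6-dimethyldodeca-2,4-dienoate
Conditions: NaH, THF, 0 °C; then 19, 0 °C to rt
Reagents that add atoms: none
Why: Horner–Wadsworth–Emmons olefination of the enal with the preformed sodium phosphonate anion gives the E disubstituted alkene under thermodynamic control, with no free base left to deprotonate the γ-position of the enal.

Step 13
Reactants: 21 ethyl (2E,4E,6S)-4,6-dimethyldodeca-2,4-dienoate
Product: 22 (2E,4E,6S)-4,6-dimethyldodeca-2,4-dienoic acid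
Conditions: LiOH·H2O, THF/MeOH/H2O, rt; then 1 M HCl
Reagents that add atoms: lithium hydroxide, [Li+].[OH-]
Why: Saponification of the ethyl ester by hydroxide addition–elimination at the acyl carbon is too mild to deprotonate the dienoate at C6′ or to move the alkenes.

Step 14
Reactants: 11 tert-butyl (E)-3-[(2S,3S)-3-hydroxy-6-oxo-3,6-dihydro-2H-pyran-2-yl]prop-2-enoate; 22 (2E,4E,6S)-4,6-dimethyldodeca-2,4-dienoic acid
Product: 23 tert-butyl (E)-3-[(2S,3S)-3-{[(2E,4E,6S)-4,6-dimethyldodeca-2,4-dienoyl]oxy}-6-oxo-3,6-dihydro-2H-pyran-2-yl]prop-2-enoate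
Conditions: N,N'-dicyclohexylcarbodiimide, 4-(dimethylamino)pyridine (10 mol%), CH2Cl2, 0 °C
Reagents that add atoms: none
Why: Steglich esterification, in which the carbodiimide activates the acid as its O-acylisourea and the pyridine catalyst transfers the acyl group to the secondary C5 hydroxyl with retention (only the O–H bond is broken), while low temperature and a catalytic amount of base protect the base-sensitive lactone.

Step 15
Reactants: 23 tert-butyl (E)-3-[(2S,3S)-3-{[(2E,4E,6S)-4,6-dimethyldodeca-2,4-dienoyl]oxy}-6-oxo-3,6-dihydro-2H-pyran-2-yl]prop-2-enoate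
Product: 24 (E)-3-[(2S,3S)-3-{[(2E,4E,6S)-4,6-dimethyldodeca-2,4-dienoyl]oxy}-6-oxo-3,6-dihydro-2H-pyran-2-yl]prop-2-enoic acid
Conditions: CF3CO2H/CH2Cl2 1:4, 0 °C to rt
Reagents that add atoms: none
Why: Acidolysis of the tert-butyl ester by alkyl–oxygen cleavage with loss of 2-methylpropene frees the acid, while the lactone, the dienoate ester and the alkenes, none of which can form a stabilised cation, should be left alone.

Compound list
1 | dimethyl (4R,5R)-2,2-dimethyl-1,3-dioxolane-4,5-dicarboxylate | COC(=O)[C@@H]1OC(C)(C)O[C@H]1C(=O)OC | starting material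
2 | (4R,5R)-2,2-dimethyl-1,3-dioxolane-4,5-dicarbaldehyde | O=C[C@@H]1OC(C)(C)O[C@H]1C=O | intermediate (not isolated)
3 | (4S,5S)-4,5-diethenyl-2,2-dimethyl-1,3-dioxolane | C=C[C@@H]1OC(C)(C)O[C@H]1C=C | intermediate
4 | (3S,4S)-hexa-1,5-diene-3,4-diol | C=C[C@H](O)[C@@H](O)C=C | intermediate
5 | (3S,4S)-4-[(tert-butyldimethylsilyl)oxy]hexa-1,5-dien-3-ol | C=C[C@H](O)[C@H](C=C)O[Si](C)(C)C(C)(C)C | intermediate
6 | acryloyl chloride | C=CC(=O)Cl | starting material
7 | (3S,4S)-4-[(tert-butyldimethylsilyl)oxy]hexa-1,5-dien-3-yl prop-2-enoate | C=CC(=O)O[C@@H](C=C)[C@H](C=C)O[Si](C)(C)C(C)(C)C | intermediate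
8 | tert-butyl prop-2-enoate | C=CC(=O)OC(C)(C)C | starting material
9 | (5S,6S)-5-[(tert-butyldimethylsilyl)oxy]-6-ethenyl-5,6-dihydro-2H-pyran-2-one | CC(C)(C)[Si](C)(C)O[C@H]1C=CC(=O)O[C@H]1C=C | intermediate (not isolated)
10 | tert-butyl (E)-3-[(2S,3S)-3-[(tert-butyldimethylsilyl)oxy]-6-oxo-3,6-dihydro-2H-pyran-2-yl]prop-2-enoate | CC(C)(C)[Si](C)(C)O[C@H]1C=CC(=O)O[C@H]1/C=C/C(=O)OC(C)(C)C | intermediate
11 | tert-butyl (E)-3-[(2S,3S)-3-hydroxy-6-oxo-3,6-dihydro-2H-pyran-2-yl]prop-2-enoate | O[C@H]1C=CC(=O)O[C@H]1/C=C/C(=O)OC(C)(C)C | intermediate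
12 | (S)-4-benzyloxazolidin-2-one | O=C1N[C@@H](Cc2ccccc2)CO1 | starting material
13 | octanoyl chloride | CCCCCCCC(=O)Cl | starting material
14 | (S)-4-benzyl-3-octanoyloxazolidin-2-one | CCCCCCCC(=O)N1[C@@H](Cc2ccccc2)COC1=O | intermediate
15 | (S)-4-benzyl-3-[(S)-2-methyloctanoyl]oxazolidin-2-one | CCCCCC[C@H](C)C(=O)N1[C@@H](Cc2ccccc2)COC1=O | intermediate
16 | (S)-2-methyloctan-1-ol | CCCCCC[C@H](C)CO | intermediate
17 | (S)-2-methyloctanal | CCCCCC[C@H](C)C=O | intermediate
18 | 2-(triphenylphosphoranylidene)propanal | CC(C=O)=P(c1ccccc1)(c1ccccc1)c1ccccc1 | starting material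
19 | (2E,4S)-2,4-dimethyldec-2-enal | CCCCCC[C@H](C)/C=C(C)/C=O | intermediate
20 | triethyl phosphonoacetate | CCOC(=O)CP(=O)(OCC)OCC | starting material
21 | ethyl (2E,4E,6S)-4,6-dimethyldodeca-2,4-dienoate | CCCCCC[C@H](C)/C=C(C)/C=C/C(=O)OCC | intermediate
22 | (2E,4E,6S)-4,6-dimethyldodeca-2,4-dienoic acid | CCCCCC[C@H](C)/C=C(C)/C=C/C(=O)O | intermediate
23 | tert-butyl (E)-3-[(2S,3S)-3-{[(2E,4E,6S)-4,6-dimethyldodeca-2,4-dienoyl]oxy}-6-oxo-3,6-dihydro-2H-pyran-2-yl]prop-2-enoate | CCCCCC[C@H](C)/C=C(C)/C=C/C(=O)O[C@H]1C=CC(=O)O[C@H]1/C=C/C(=O)OC(C)(C)C | intermediate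
24 | (E)-3-[(2S,3S)-3-{[(2E,4E,6S)-4,6-dimethyldodeca-2,4-dienoyl]oxy}-6-oxo-3,6-dihydro-2H-pyran-2-yl]prop-2-enoic acid | CCCCCC[C@H](C)/C=C(C)/C=C/C(=O)O[C@H]1C=CC(=O)O[C@H]1/C=C/C(=O)O | target

Total step count: 15.
Longest linear sequence: 9 steps (steps 7 to 13, then 14 and 15); the lactone branch (steps 1 to 6) joins at step 14.

Steps most likely to fail

1. Step 5. The cross metathesis at the hindered, oxygen-flanked C6 vinyl group may stall as the catalyst decays and the acrylate homodimerises, and part of the material may close to the five-membered lactone. In the fallback the ring closure is run alone, without acrylate, and the vinyl lactone 9 is isolated. From 9 the terminal alkene is cleaved by Lemieux–Johnson oxidation (OsO4 cat., NaIO4, 2,6-lutidine, dioxane/H2O, rt), the electron-poor ring alkene reacting far more slowly with OsO4, to give (2R,3S)-3-[(tert-butyldimethylsilyl)oxy]-6-oxo-3,6-dihydro-2H-pyran-2-carbaldehyde F1. This aldehyde is used crude and cold in a Wittig olefination with tert-butyl (triphenylphosphoranylidene)acetate (CH2Cl2, 0 °C), which comes back to the route at 10. C7=C8 is then formed by carbonyl olefination instead of metathesis, while the ring still arises by metathesis.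

2. Step 14. The C6 hydrogen is vinylogously acidified by the enoate, so base may induce loss of the new acyloxy group across C5–C6 towards an aromatic pyran-2-one; the lactone acyl group may also migrate to the free C5 hydroxyl, or the O-acylisourea may rearrange to an unreactive N-acylurea. The fallback moves the acylation ahead of the cross metathesis, to a stage where C6–H is only allylic. Setting out from 9 (isolated as above), HF·pyridine in THF gives (5S,6S)-6-ethenyl-5-hydroxy-5,6-dihydro-2H-pyran-2-one F2. Esterification of F2 with 22 (N,N'-dicyclohexylcarbodiimide, catalytic 4-(dimethylamino)pyridine, CH2Cl2, 0 °C) gives (2S,3S)-2-ethenyl-6-oxo-3,6-dihydro-2H-pyran-3-yl (2E,4E,6S)-4,6-dimethyldodeca-2,4-dienoate F3. Cross metathesis of F3 with 8 under the catalyst of step 5 comes back to the route at 23; the trisubstituted and the ester-conjugated alkenes of the dienoate should be much slower partners than the terminal vinyl group.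

3. Step 1. The aluminium hemiacetal may collapse early with over-reduction to the alcohol, excess ylide may epimerise the dialdehyde, and the volatile diene may be lost on concentration. In the fallback, setting out from 1, complete reduction with LiAlH4 (THF, 0 °C) gives [(4S,5S)-2,2-dimethyl-1,3-dioxolane-4,5-diyl]dimethanol F4. Swern oxidation of F4 ((COCl)2, DMSO, Et3N, CH2Cl2, −78 °C) generates the dialdehyde 2 under non-reducing conditions, and Ph3P=CH2 is added to the cold mixture, which comes back to the route at 3. Compound 3 is then carried into step 2 as a solution without evaporation to dryness.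

Further compounds
F1 | step 5 | (2R,3S)-3-[(tert-butyldimethylsilyl)oxy]-6-oxo-3,6-dihydro-2H-pyran-2-carbaldehyde | CC(C)(C)[Si](C)(C)O[C@H]1C=CC(=O)O[C@H]1C=O
F2 | step 14 | (5S,6S)-6-ethenyl-5-hydroxy-5,6-dihydro-2H-pyran-2-one | O[C@H]1C=CC(=O)O[C@H]1C=C
F3 | step 14 | (2S,3S)-2-ethenyl-6-oxo-3,6-dihydro-2H-pyran-3-yl (2E,4E,6S)-4,6-dimethyldodeca-2,4-dienoate | CCCCCC[C@H](C)/C=C(C)/C=C/C(=O)O[C@H]1C=CC(=O)O[C@H]1C=C
F4 | step 1 | [(4S,5S)-2,2-dimethyl-1,3-dioxolane-4,5-diyl]dimethanol | OC[C@@H]1OC(C)(C)O[C@H]1CO
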